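**Plan**

Rings: A = 4-methoxyphenyl, B = 4-hydroxy-2-methoxyphenyl, C = central 2,6-dimethoxyaryl, D = 4-hydroxyphenyl of the stilbene. C* is the only stereocentre. Enabling feature: C* is the benzylic carbon on C1 of ring C, and the neighbouring C2 carries oxygen, so O–C2–C1–C* is a masked O=C–C=C heterodiene (an ortho-quinone methide).
Cuts: (a) the ring C (C4)–CH= bond of the stilbene (Heck). (b) The ring B–CH2 bond (aryl Grignard on a lactol carbon, then removal of the carbinol oxygen) and one ring C O–CH3 bond. (c) In one operation, C*–ring A, C*–CH2 and the O–CH bond of a 2-alkoxychroman.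
Forward: ring C is prepared as an O-Boc salicylaldehyde, and Grignard-triggered quinone methide formation with [4+2] capture by a chiral vinyl ether closes the only new ring, a dihydropyran. This ring is reopened at its acetal carbon to take up ring B, and O-methylation, benzylic deoxygenation, Heck coupling and deprotection complete the chain.
Stereochemistry: C* (S) is set in the cycloaddition by the (1S,2R)-2-phenylcyclohexyl group on the vinyl ether (endo approach, E-quinone methide). The E-alkene comes from the Heck reaction, and the acetal and carbinol centres are transient.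

Key step: step 5

Assumption: the sense of induction follows the shielding model in step 5 (s-trans vinyl ether, endo approach, attack anti to the phenyl group). The absolute configuration of the bromine-containing cycloadduct should be checked by anomalous-dispersion X-ray analysis. The equally available (1R,2S)-alcohol would be taken through the same steps if the model failed.

**Route**

Step 1
Reactants: 1 4-bromo-2,6-difluorobenzaldehyde
Product: 2 4-bromo-2,6-dimethoxybenzaldehyde
Conditions: NaOMe (3 equiv), MeOH, reflux
Reagents that add atoms: sodium methoxide, C[O-].[Na+]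
Why: Twofold nucleophilic aromatic substitution (addition–elimination) should exchange only the C–F bonds, because both fluorides are ortho to the formyl group and leave far more readily than the para bromide.

Step 2
Reactants: 2 4-bromo-2,6-dimethoxybenzaldehyde
Product: 3 4-bromo-2-hydroxy-6-methoxybenzaldehyde
Conditions: BCl3 (1.1 equiv), CH2Cl2, −78 → 0 °C; then H2O
Reagents that add atoms: none
Why: In this chelation-directed aryl methyl ether cleavage, BCl3 bridges the formyl oxygen and one flanking methoxy group, chloride removes that methyl, and the resulting boron chelate occupies the carbonyl so that the second methoxy group should survive one equivalent of reagent.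

Step 3
Reactants: 3 4-bromo-2-hydroxy-6-methoxybenzaldehyde
Product: 4 tert-butyl (5-bromo-2-formyl-3-methoxyphenyl) carbonate
Conditions: Boc2O, i-Pr2NEt, DMAP (cat.), CH2Cl2, 0 °C → rt
Reagents that add atoms: di-tert-butyl dicarbonate, CC(C)(C)OC(=O)OC(=O)OC(C)(C)C
Why: DMAP-catalysed O-acylation of the phenol gives the aryl tert-butyl carbonate, and the aldehyde and aryl bromide are inert under these conditions.

Step 4
Reactants: 5 (1S,2R)-2-phenylcyclohexan-1-ol
Product: 6 (1S,2R)-2-phenylcyclohexyl vinyl ether
Conditions: Hg(OAc)2 (10 mol %), ethyl vinyl ether (solvent), reflux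
Reagents that add atoms: ethyl vinyl ether, C=COCC
Why: Hg(OAc)2-catalysed transvinylation (reversible alkoxymercuration and de-alkoxymercuration) is driven by the excess ethyl vinyl ether and never breaks the carbinol C–O bond, so both auxiliary stereocentres are retained.

Step 5
Reactants: 4 tert-butyl (5-bromo-2-formyl-3-methoxyphenyl) carbonate; 6 (1S,2R)-2-phenylcyclohexyl vinyl ether; 7 4-methoxyphenylmagnesium bromide
Product: 11 (2R,4S)-7-bromo-5-methoxy-4-(4-methoxyphenyl)-2-{[(1S,2R)-2-phenylcyclohexyl]oxy}chromane (2,4-cis), via bromomagnesium alkoxide adduct 8 (not isolated), via Boc-migrated magnesium phenoxide 9 (not isolated), via (E)-ortho-quinone methide 10 (not isolated)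
Conditions: 4, 6 (2.5 equiv), Et2O, −78 °C; 7 (1.05 equiv, THF solution); −78 °C → rt
Reagents that add atoms: none
Why: Grignard reagent 7 adds at −78 °C to the formyl group of 4 to give alkoxide 8, the Boc group moves from the phenolic to the benzylic oxygen (9), and on warming the magnesium phenoxide expels tert-butyl carbonate to unmask the (E)-ortho-quinone methide 10, which the electron-rich alkene of 6 captures as it forms. The closest known reaction type is this same Grignard-triggered release of ortho-quinone methides from O-Boc salicylaldehydes, coupled to an inverse-electron-demand hetero-Diels–Alder reaction with enol ethers, chiral 2-arylcyclohexyl vinyl ethers included. The dihydropyran ring closes by an intermolecular, concerted but asynchronous [4+2] cycloaddition in which O=C8a–C4a=C* supplies four ring atoms and the vinyl group two, with rearomatisation of ring C as the driving force. C2 is controlled by the auxiliary, because in the reactive s-trans rotamer of 6, with the carbinol C–H eclipsing the O–vinyl bond, the phenyl group covers the Si face of the oxygen-bearing vinyl carbon and the heterodiene oxygen bonds to the open Re face (2R); C4, which is C*, is controlled by the endo placement of the alkoxy group under the heterodiene together with the E geometry of 10, which translate 2R into the 2,4-cis (4S) product. The step needs regioselectivity, secured by polarity (nucleophilic CH2 terminus to electrophilic C*, acetal carbon to oxygen), chemoselectivity, secured by the much faster attack of 7 on the aldehyde than on the carbonate or aryl bromide at −78 °C and by limiting 7 to 1.05 equiv so that none remains to add to 10, and a single alkene geometry in 10, favoured because the anisyl group turns away from the magnesium-bound oxygen towards the methoxy group, whose methyl can rotate aside. Because the auxiliary stays in 11, any C4 epimer is a diastereomer and should be removable by chromatography or crystallisation before the auxiliary is cleaved.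

Step 6
Reactants: 11 (2R,4S)-7-bromo-5-methoxy-4-(4-methoxyphenyl)-2-{[(1S,2R)-2-phenylcyclohexyl]oxy}chromane
Product: 12 (4S)-7-bromo-5-methoxy-4-(4-methoxyphenyl)chroman-2-ol (anomer mixture)
Conditions: camphorsulfonic acid, MeCN/H2O, 60 °C
Reagents that add atoms: water, O
Why: Acid-catalysed acetal hydrolysis proceeds through the cyclic oxocarbenium ion at C2, releases the auxiliary alcohol for recovery and makes or breaks no bond at C4, so C* should be preserved.

Step 7
Reactants: 13 4-bromo-3-methoxyphenol
Product: 14 (4-bromo-3-methoxyphenoxy)triisopropylsilane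
Conditions: i-Pr3SiCl, imidazole, DMF, rt
Reagents that add atoms: triisopropylsilyl chloride, CC(C)[Si](Cl)(C(C)C)C(C)C
Why: Imidazole-promoted silylation installs a bulky aryl silyl ether that should survive Grignard formation, K2CO3/MeI, CF3CO2H/Et3SiH and Heck conditions, yet is removed by fluoride without affecting a stilbene.

Step 8
Reactants: 12 (4S)-7-bromo-5-methoxy-4-(4-methoxyphenyl)chroman-2-ol; 14 (4-bromo-3-methoxyphenoxy)triisopropylsilane
Product: 16 (3S)-3-(4-bromo-2-hydroxy-6-methoxyphenyl)-3-(4-methoxyphenyl)-1-[2-methoxy-4-(triisopropylsilyloxy)phenyl]propan-1-ol (epimer mixture at C1), via aryl Grignard reagent 15 (not isolated)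
Conditions: 14 (2.5 equiv), Mg, I2 (cat.), THF, reflux; then 12, THF, 0 °C → rt; neutral aqueous work-up
Reagents that add atoms: none
Why: In this Grignard addition to a lactol, the first equivalent of 15 deprotonates 12 and opens it to the magnesium phenoxide aldehyde and the second adds to the carbonyl; the new carbinol centre forms without control but is erased in step 10, and C* is not involved.

Step 9
Reactants: 16 (3S)-3-(4-bromo-2-hydroxy-6-methoxyphenyl)-3-(4-methoxyphenyl)-1-[2-methoxy-4-(triisopropylsilyloxy)phenyl]propan-1-ol
Product: 17 (3S)-3-(4-bromo-2,6-dimethoxyphenyl)-3-(4-methoxyphenyl)-1-[2-methoxy-4-(triisopropylsilyloxy)phenyl]propan-1-ol (epimer mixture at C1)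
Conditions: MeI, K2CO3, acetone, reflux
Reagents that add atoms: iodomethane, CI
Why: In this Williamson ether synthesis K2CO3 ionises only the phenol and not the secondary alcohol, and capping this oxygen also removes the internal nucleophile that would otherwise trap the benzylic cation of the next step.

Step 10
Reactants: 17 (3S)-3-(4-bromo-2,6-dimethoxyphenyl)-3-(4-methoxyphenyl)-1-[2-methoxy-4-(triisopropylsilyloxy)phenyl]propan-1-ol
Product: 18 {4-[(3S)-3-(4-bromo-2,6-dimethoxyphenyl)-3-(4-methoxyphenyl)propyl]-3-methoxyphenoxy}triisopropylsilane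
Conditions: Et3SiH (5 equiv), CF3CO2H (3 equiv), CH2Cl2, −20 → 0 °C
Reagents that add atoms: none
Why: In this ionic hydrogenation (ionic deoxygenation) the carbinol ionises readily because ring B carries ortho and para oxygen donors, and excess silane should deliver hydride to the cation faster than it can cyclise or eliminate, while the aryl bromide, the aryl silyl ether and the remote C* stay untouched.

Step 11
Reactants: 18 {4-[(3S)-3-(4-bromo-2,6-dimethoxyphenyl)-3-(4-methoxyphenyl)propyl]-3-methoxyphenoxy}triisopropylsilane; 19 4-acetoxystyrene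
Product: 20 4-[(E)-2-(3,5-dimethoxy-4-{(1S)-1-(4-methoxyphenyl)-3-[2-methoxy-4-(triisopropylsilyloxy)phenyl]propyl}phenyl)ethenyl]phenyl acetate
Conditions: Pd(OAc)2 (5 mol %), P(o-tol)3 (12 mol %), Et3N, DMF, 100 °C
Reagents that add atoms: none
Why: In this Mizoroki–Heck reaction zerovalent palladium inserts into the unhindered C–Br bond, syn carbopalladation places the aryl group on the terminal styrene carbon, and syn β-hydride elimination from the less crowded rotamer gives the E-stilbene.

Step 12
Reactants: 20 4-[(E)-2-(3,5-dimethoxy-4-{(1S)-1-(4-methoxyphenyl)-3-[2-methoxy-4-(triisopropylsilyloxy)phenyl]propyl}phenyl)ethenyl]phenyl acetate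
Product: 22 4-[(3S)-3-{4-[(E)-2-(4-hydroxyphenyl)ethenyl]-2,6-dimethoxyphenyl}-3-(4-methoxyphenyl)propyl]-3-methoxyphenol (CNP0182684.1), via TIPS-protected stilbenol 21 (not isolated)
Conditions: K2CO3 (0.2 equiv), MeOH/THF, rt; then Bu4NF, rt; aqueous work-up
Reagents that add atoms: none
Why: Base-catalysed transesterification removes the aryl acetate and fluoride-induced desilylation then frees the ring B phenol, and both are mild reactions that should not isomerise the stilbene, cleave a methyl ether or affect C*.

**Compound list**

1 | 4-bromo-2,6-difluorobenzaldehyde | O=Cc1c(F)cc(Br)cc1F | starting material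
2 | 4-bromo-2,6-dimethoxybenzaldehyde | COc1cc(Br)cc(OC)c1C=O | intermediate
3 | 4-bromo-2-hydroxy-6-methoxybenzaldehyde | COc1cc(Br)cc(O)c1C=O | intermediate
4 | tert-butyl (5-bromo-2-formyl-3-methoxyphenyl) carbonate | CC(C)(C)OC(=O)Oc1cc(Br)cc(OC)c1C=O | intermediate
5 | (1S,2R)-2-phenylcyclohexan-1-ol | O[C@H]1CCCC[C@@H]1c1ccccc1 | starting material
6 | (1S,2R)-2-phenylcyclohexyl vinyl ether | C=CO[C@H]1CCCC[C@@H]1c1ccccc1 | intermediate
7 | 4-methoxyphenylmagnesium bromide | COc1ccc([Mg]Br)cc1 | starting material
8 | bromomagnesium [4-bromo-2-(tert-butoxycarbonyloxy)-6-methoxyphenyl](4-methoxyphenyl)methoxide | COc1ccc(C(O[Mg]Br)c2c(OC)cc(Br)cc2OC(=O)OC(C)(C)C)cc1 | intermediate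
9 | bromomagnesium 5-bromo-2-[(tert-butoxycarbonyloxy)(4-methoxyphenyl)methyl]-3-methoxyphenoxide | COc1ccc(C(OC(=O)OC(C)(C)C)c2c(OC)cc(Br)cc2O[Mg]Br)cc1 | intermediate
10 | (6E)-3-bromo-5-methoxy-6-(4-methoxybenzylidene)cyclohexa-2,4-dien-1-one | COc1ccc(/C=C2/C(=O)C=C(Br)C=C2OC)cc1 | intermediate
11 | (2R,4S)-7-bromo-5-methoxy-4-(4-methoxyphenyl)-2-{[(1S,2R)-2-phenylcyclohexyl]oxy}chromane | COc1ccc([C@@H]2C[C@H](O[C@H]3CCCC[C@@H]3c3ccccc3)Oc3cc(Br)cc(OC)c23)cc1 | intermediate
12 | (4S)-7-bromo-5-methoxy-4-(4-methoxyphenyl)chroman-2-ol, anomer mixture | COc1ccc([C@@H]2CC(O)Oc3cc(Br)cc(OC)c23)cc1 | intermediate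
13 | 4-bromo-3-methoxyphenol | COc1cc(O)ccc1Br | starting material
14 | (4-bromo-3-methoxyphenoxy)triisopropylsilane | COc1cc(O[Si](C(C)C)(C(C)C)C(C)C)ccc1Br | intermediate
15 | [2-methoxy-4-(triisopropylsilyloxy)phenyl]magnesium bromide | COc1cc(O[Si](C(C)C)(C(C)C)C(C)C)ccc1[Mg]Br | intermediate
16 | (3S)-3-(4-bromo-2-hydroxy-6-methoxyphenyl)-3-(4-methoxyphenyl)-1-[2-methoxy-4-(triisopropylsilyloxy)phenyl]propan-1-ol, C1 epimers | COc1ccc([C@H](CC(O)c2ccc(O[Si](C(C)C)(C(C)C)C(C)C)cc2OC)c2c(O)cc(Br)cc2OC)cc1 | intermediate
17 | (3S)-3-(4-bromo-2,6-dimethoxyphenyl)-3-(4-methoxyphenyl)-1-[2-methoxy-4-(triisopropylsilyloxy)phenyl]propan-1-ol, C1 epimers | COc1ccc([C@H](CC(O)c2ccc(O[Si](C(C)C)(C(C)C)C(C)C)cc2OC)c2c(OC)cc(Br)cc2OC)cc1 | intermediate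
18 | {4-[(3S)-3-(4-bromo-2,6-dimethoxyphenyl)-3-(4-methoxyphenyl)propyl]-3-methoxyphenoxy}triisopropylsilane | COc1ccc([C@H](CCc2ccc(O[Si](C(C)C)(C(C)C)C(C)C)cc2OC)c2c(OC)cc(Br)cc2OC)cc1 | intermediate
19 | 4-acetoxystyrene (4-ethenylphenyl acetate) | C=Cc1ccc(OC(C)=O)cc1 | starting material
20 | 4-[(E)-2-(3,5-dimethoxy-4-{(1S)-1-(4-methoxyphenyl)-3-[2-methoxy-4-(triisopropylsilyloxy)phenyl]propyl}phenyl)ethenyl]phenyl acetate | COc1ccc([C@H](CCc2ccc(O[Si](C(C)C)(C(C)C)C(C)C)cc2OC)c2c(OC)cc(/C=C/c3ccc(OC(C)=O)cc3)cc2OC)cc1 | intermediate
21 | 4-[(E)-2-(3,5-dimethoxy-4-{(1S)-1-(4-methoxyphenyl)-3-[2-methoxy-4-(triisopropylsilyloxy)phenyl]propyl}phenyl)ethenyl]phenol | COc1ccc([C@H](CCc2ccc(O[Si](C(C)C)(C(C)C)C(C)C)cc2OC)c2c(OC)cc(/C=C/c3ccc(O)cc3)cc2OC)cc1 | intermediate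
22 | 4-[(3S)-3-{4-[(E)-2-(4-hydroxyphenyl)ethenyl]-2,6-dimethoxyphenyl}-3-(4-methoxyphenyl)propyl]-3-methoxyphenol (CNP0182684.1) | COc1ccc([C@H](CCc2ccc(O)cc2OC)c2c(OC)cc(/C=C/c3ccc(O)cc3)cc2OC)cc1 | target

**Step count**

Total steps: 12. Longest linear sequence: 10 (steps 1, 2, 3, 5, 6, 8, 9, 10, 11, 12).

**Steps most likely to fail**

Step 5. The configuration at C* could erode through three channels: leakage via the Z-quinone methide (the exocyclic carbon is flanked by oxygen substituents on both sides), partial exo approach, or insufficient facial bias of the auxiliary. The quinone methide could also be consumed by dimerisation or by residual Grignard reagent. The fallback replaces auxiliary control by catalyst control and sets out from 3. A Wittig olefination with lactonisation (Ph3P=CHCO2Et, hot N,N-diethylaniline) would give 7-bromo-5-methoxycoumarin F1. A Hayashi–Miyaura 1,4-addition of 4-methoxyphenylboronic acid (Rh(acac)(C2H4)2, (S)-SEGPHOS, dioxane/H2O, 60 °C) would then give (4S)-7-bromo-5-methoxy-4-(4-methoxyphenyl)chroman-2-one F2. Half-reduction with i-Bu2AlH in toluene at −78 °C returns to the route at 12.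

Step 10. The benzylic cation could be intercepted before hydride transfer. An ortho-methoxy oxygen of ring C could attack with loss of its methyl group and close a flavan, ring A could attack in a Friedel–Crafts closure to an indane, or elimination followed by oligomerisation could compete. The fallback avoids a free cation and sets out from 17. Burgess dehydration (syn elimination, benzene, 50 °C) would give {4-[(1E,3S)-3-(4-bromo-2,6-dimethoxyphenyl)-3-(4-methoxyphenyl)prop-1-en-1-yl]-3-methoxyphenoxy}triisopropylsilane F3. Diimide reduction (TsNHNH2, NaOAc, THF/H2O, reflux) saturates the alkene without touching the aryl bromide and returns to the route at 18.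

Step 8. The basic Grignard reagent could enolise the ring-opened hydroxy aldehyde, the magnesium lactolate could open incompletely, or the free phenol could cyclise onto the easily ionised carbinol during work-up or chromatography. The fallback changes the electrophile and the order of events and sets out from 12. Ring-opening O-methylation (MeI, K2CO3, DMF, rt) would give (3S)-3-(4-bromo-2,6-dimethoxyphenyl)-3-(4-methoxyphenyl)propanal F4. Addition of 15 (1.3 equiv, THF, −78 °C) to this free aldehyde returns to the route directly at 17, so that phenol and carbinol never coexist.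

**Further compounds**

F1 | step 5 | 7-bromo-5-methoxycoumarin | COc1cc(Br)cc2OC(=O)C=Cc12
F2 | step 5 | (4S)-7-bromo-5-methoxy-4-(4-methoxyphenyl)chroman-2-one | COc1ccc([C@@H]2CC(=O)Oc3cc(Br)cc(OC)c23)cc1
F3 | step 10 | {4-[(1E,3S)-3-(4-bromo-2,6-dimethoxyphenyl)-3-(4-methoxyphenyl)prop-1-en-1-yl]-3-methoxyphenoxy}triisopropylsilane | COc1ccc([C@H](/C=C/c2ccc(O[Si](C(C)C)(C(C)C)C(C)C)cc2OC)c2c(OC)cc(Br)cc2OC)cc1
F4 | step 8 | (3S)-3-(4-bromo-2,6-dimethoxyphenyl)-3-(4-methoxyphenyl)propanal | COc1ccc([C@H](CC=O)c2c(OC)cc(Br)cc2OC)cc1
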